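**Retrosynthetic overview**
- The α-methylene-γ-lactone is the last ring formed, by carbonylative closure of a C6-hydroxy/C7-ethynyl pair; C15 acetylation, C2 tigloylation and C8 desilylation finish the target.
- The ten-membered carbocycle is closed before that through the C1–C2 bond (Nozaki–Hiyama–Kishi, (Z)-vinyl iodide + aldehyde) on a chain held by a temporary C15–O6 butenolide.
- The C6/C7/C8 triad and the cis C15/C6 arrangement come from Baeyer–Villiger excision (C15–C8 cleavage) of an all-trans cyclohexenone whose ring carbons are C4, C5, C6, C7, C8 and C15.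
- That cyclohexenone comes from enantioselective conjugate alkynylation (C7) and trans-alkylation (C8) of a para-quinone monoketal, made by oxidative dearomatisation of 2-allylphenol (key step).
- C9/C10/C14/C1 come from propargyl alcohol via (Z)-3-iodo-2-methylallyl bromide, C12 from CO, and C3/C2 from the allyl group of the phenol.

Assumption: positions are labelled with germacrane numbering (ring C1–C10, lactone carbons C11–C13 with C12 on O6, C14 methyl on C10, C15 on C4). In this numbering the target is (2S,6R,7R,8R), C9 is cis to C2 across C1=C10, and C15 is cis to C6 across C4=C5.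

**Route**

Step 1
Reactants: 1 2-allylphenol
Product: 3 2-allyl-4,4-dimethoxycyclohexa-2,5-dien-1-one, via 2-allyl-4-methoxyphenol 2 (not isolated)
Conditions: PhI(OAc)2 (2.2 equiv), MeOH, 0 °C → rt
Reagents that add atoms: methanol, CO
Why: Oxidative dearomatisation of a phenol to a para-quinone monoketal: two successive oxidations by the hypervalent iodine reagent trap methanol twice at the free para position, which breaks the aromatic ring and lays out its six carbons as C15 (carbonyl), C4, C5, C6 (ketal), C7 and C8 of the target; no stereocentre is formed.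

Step 2
Reactants: 3 2-allyl-4,4-dimethoxycyclohexa-2,5-dien-1-one
Product: 4 (5S)-2-allyl-4,4-dimethoxy-5-[(trimethylsilyl)ethynyl]cyclohex-2-en-1-one
Conditions: Me2AlC≡CSiMe3 (from HC≡CSiMe3, n-BuLi, Me2AlCl), Ni(acac)2 (5 mol%), chiral tert-butyl cyano-bis(oxazoline) ligand (6 mol%), t-BuOMe, 0 °C; aq. Rochelle salt
Reagents that add atoms: (trimethylsilyl)acetylene, C#C[Si](C)(C)C (transferred as its dimethylaluminium acetylide)
Why: Nickel-catalysed enantioselective conjugate alkynylation of a cyclic enone: the chiral nickel catalyst adds the alkynyl group to one face of the unsubstituted C7=C8 enone (the allyl-bearing C4=C5 enone is alpha-substituted and slower), so C7 is set by catalyst control, the ligand antipode that gives (5S)-4 being used.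

Step 3
Reactants: 5 propargyl alcohol
Product: 6 (2Z)-3-iodo-2-methylprop-2-en-1-ol
Conditions: MeMgBr (2.5 equiv), CuI (10 mol%), Et2O, −10 °C → rt; then I2, −78 → 0 °C
Reagents that add atoms: methylmagnesium bromide, C[Mg]Br; iodine, II
Why: Copper-catalysed anti-carbomagnesiation of the propargylic alkoxide places methyl on the internal carbon and magnesium on the terminal carbon cis to CH2O (five-membered chelate), and iodinolysis with retention gives only the (Z)-iodoalkene.

Step 4
Reactants: 6 (2Z)-3-iodo-2-methylprop-2-en-1-ol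
Product: 7 (1Z)-3-bromo-1-iodo-2-methylprop-1-ene
Conditions: CBr4, PPh3, CH2Cl2, 0 °C
Reagents that add atoms: carbon tetrabromide, BrC(Br)(Br)Br
Why: Appel bromination of a primary allylic alcohol proceeds by SN2 at carbon and leaves the (Z)-iodoalkene untouched.

Step 5
Reactants: 4 (5S)-2-allyl-4,4-dimethoxy-5-[(trimethylsilyl)ethynyl]cyclohex-2-en-1-one; 7 (1Z)-3-bromo-1-iodo-2-methylprop-1-ene
Product: 9 (5S,6R)-2-allyl-6-[(2Z)-3-iodo-2-methylprop-2-en-1-yl]-5-[(trimethylsilyl)ethynyl]cyclohex-2-ene-1,4-dione, via alkylated ketal 8 (not isolated)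
Conditions: LiN(iPr)2, THF, −78 °C; 7, DMPU, −78 → −30 °C; then 1 M HCl, THF, 0 °C
Reagents that add atoms: water, O
Why: Enolate alkylation followed by ketal hydrolysis: deprotonation is possible only at C8, the allylic bromide attacks the lithium enolate anti to the neighbouring C7 alkynyl group (trans product, also the thermodynamic epimer), and cold dilute acid then unmasks the C6 ketone.

Step 6
Reactants: 9 (5S,6R)-2-allyl-6-[(2Z)-3-iodo-2-methylprop-2-en-1-yl]-5-[(trimethylsilyl)ethynyl]cyclohex-2-ene-1,4-dione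
Product: 10 (4R,5S,6R)-2-allyl-4-hydroxy-6-[(2Z)-3-iodo-2-methylprop-2-en-1-yl]-5-[(trimethylsilyl)ethynyl]cyclohex-2-en-1-one
Conditions: NaBH4, CeCl3·7H2O, MeOH, −78 °C
Reagents that add atoms: none
Why: Luche 1,2-reduction takes the less hindered C6 carbonyl (the C15 carbonyl is flanked by two substituted carbons), and axial hydride delivery gives the equatorial alcohol trans to the C7 substituent, completing the all-trans C6/C7/C8 triad.

Step 7
Reactants: 10 (4R,5S,6R)-2-allyl-4-hydroxy-6-[(2Z)-3-iodo-2-methylprop-2-en-1-yl]-5-[(trimethylsilyl)ethynyl]cyclohex-2-en-1-one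
Product: 12 (5R)-3-allyl-5-[(1R,2R,4Z)-2-hydroxy-5-iodo-4-methyl-1-[(trimethylsilyl)ethynyl]pent-4-en-1-yl]furan-2(5H)-one, via seven-membered lactone 11 (not isolated)
Conditions: (Me3SiO)2, SnCl4 (10 mol%), trans-cyclohexane-1,2-diamine (10 mol%), 4 Å MS, CH2Cl2, rt; then camphorsulfonic acid (cat.), CH2Cl2, rt
Reagents that add atoms: bis(trimethylsilyl) peroxide, C[Si](C)(C)OO[Si](C)(C)C
Why: Baeyer–Villiger oxidation with a tin-activated silyl peroxide that leaves C=C bonds alone inserts oxygen between C15 and the better-migrating secondary carbon C8 with retention (this fixes the C8–O stereocentre), and the cis C6 hydroxyl then opens the strained seven-membered lactone by acid-catalysed translactonisation to the butenolide, freeing the C8 hydroxyl.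

Step 8
Reactants: 12 (5R)-3-allyl-5-[(1R,2R,4Z)-2-hydroxy-5-iodo-4-methyl-1-[(trimethylsilyl)ethynyl]pent-4-en-1-yl]furan-2(5H)-one
Product: 13 (5R)-3-allyl-5-[(1S,2R,4Z)-5-iodo-4-methyl-2-(triethylsilyloxy)-1-[(trimethylsilyl)ethynyl]pent-4-en-1-yl]furan-2(5H)-one
Conditions: Et3SiOTf, 2,6-lutidine, CH2Cl2, −78 °C
Reagents that add atoms: triethylsilyl trifluoromethanesulfonate, CC[Si](CC)(CC)OS(=O)(=O)C(F)(F)F
Why: Silyl ether formation at the only free hydroxyl (C8), which later keeps C8–OH out of the lactone closure.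

Step 9
Reactants: 13 (5R)-3-allyl-5-[(1S,2R,4Z)-5-iodo-4-methyl-2-(triethylsilyloxy)-1-[(trimethylsilyl)ethynyl]pent-4-en-1-yl]furan-2(5H)-one
Product: 14 2-{(5R)-5-[(1S,2R,4Z)-5-iodo-4-methyl-2-(triethylsilyloxy)-1-[(trimethylsilyl)ethynyl]pent-4-en-1-yl]-2-oxo-2,5-dihydrofuran-3-yl}acetaldehyde
Conditions: OsO4 (2 mol%), NaIO4, 2,6-lutidine, dioxane/H2O 3:1, rt
Reagents that add atoms: osmium tetroxide, O=[Os](=O)(=O)=O (catalytic oxygen carrier); sodium periodate, [Na+].[O-]I(=O)(=O)=O (stoichiometric oxygen source)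
Why: Lemieux–Johnson cleavage: the monosubstituted allyl alkene is dihydroxylated faster than the iodine-deactivated trisubstituted alkene or the electron-poor butenolide, and periodate cleaves the diol to the C2 aldehyde with loss of the terminal carbon.

Step 10
Reactants: 14 2-{(5R)-5-[(1S,2R,4Z)-5-iodo-4-methyl-2-(triethylsilyloxy)-1-[(trimethylsilyl)ethynyl]pent-4-en-1-yl]-2-oxo-2,5-dihydrofuran-3-yl}acetaldehyde
Product: 15 (2S,6R,7S,8R)-macrocyclic butenolide alcohol: ten-membered ring C1–C10 with (1(10)Z)-olefin, C15(=O)–O bridge from C4 to C6 (C4=C5 in the butenolide), 2-OH, 7-(trimethylsilyl)ethynyl, 8-triethylsilyloxy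
Conditions: CrCl2 (10 equiv), NiCl2 (2 mol%), DMSO/THF, rt, 2 mM (slow addition)
Reagents that add atoms: none
Why: Nozaki–Hiyama–Kishi reaction: zerovalent nickel inserts into the C1–I bond with retention of the (Z)-geometry, the alkenylchromium species adds only to the aldehyde under high dilution to close the ten-membered ring, and the C2 carbinol is set by substrate control in the cyclic transition state, the (2S)-epimer being taken as the major one.

Step 11
Reactants: 15 (2S,6R,7S,8R)-macrocyclic butenolide alcohol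
Product: 17 (2S,6R,7S,8R)-7-ethynyl-4-(hydroxymethyl)-10-methyl-8-(triethylsilyloxy)cyclodeca-1(10)Z,4-diene-2,6-diol (germacrane numbering; C15 hydroxymethyl cis to C6), via silylated triol 16 (not isolated)
Conditions: iBu2AlH (6 equiv), CH2Cl2, −78 → 0 °C; then MeOH, K2CO3, rt
Reagents that add atoms: none
Why: Hydride 1,2-reduction of the unsaturated lactone goes through the lactol to the ene-1,4-diol whose geometry is inherited from the five-membered ring, and methanolic carbonate then removes only the alkynyl trimethylsilyl group while the secondary triethylsilyl ether survives.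

Step 12
Reactants: 17 (2S,6R,7S,8R)-7-ethynyl-4-(hydroxymethyl)-10-methyl-8-(triethylsilyloxy)cyclodeca-1(10)Z,4-diene-2,6-diol
Product: 18 (2S,6R,7S,8R)-2,15-dihydroxy-8-(triethylsilyloxy)germacra-1(10)Z,4,11(13)-trien-12,6-olide
Conditions: PdCl2 (10 mol%), thiourea (10 mol%), CO (1 atm), acetone, 50 °C
Reagents that add atoms: carbon monoxide, [C-]#[O+]
Why: Palladium-catalysed cyclocarbonylation of a homopropargylic alcohol: the C6 alkoxycarbonyl–palladium species adds cis across the neighbouring alkyne and protonolysis gives the exo-methylene lactone; only the C6 hydroxyl is both free and adjacent to the alkyne-bearing carbon, and the existing trans C6/C7 relationship gives the trans-fused lactone.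

Step 13
Reactants: 18 (2S,6R,7S,8R)-2,15-dihydroxy-8-(triethylsilyloxy)germacra-1(10)Z,4,11(13)-trien-12,6-olide
Product: 19 (2S,6R,7S,8R)-15-acetoxy-2-hydroxy-8-(triethylsilyloxy)germacra-1(10)Z,4,11(13)-trien-12,6-olide
Conditions: Ac2O (1.1 equiv), 2,4,6-collidine, CH2Cl2, −40 °C
Reagents that add atoms: acetic anhydride, CC(=O)OC(C)=O
Why: Kinetically selective acylation: the primary allylic C15 hydroxyl reacts much faster than the secondary C2 hydroxyl with one equivalent of anhydride at low temperature.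

Step 14
Reactants: 19 (2S,6R,7S,8R)-15-acetoxy-2-hydroxy-8-(triethylsilyloxy)germacra-1(10)Z,4,11(13)-trien-12,6-olide
Product: 20 (2S,6R,7S,8R)-15-acetoxy-2-tigloyloxy-8-(triethylsilyloxy)germacra-1(10)Z,4,11(13)-trien-12,6-olide
Conditions: tigloyl chloride, pyridine, DMAP (cat.), CH2Cl2, 0 °C → rt
Reagents that add atoms: tigloyl chloride, C/C=C(\C)C(Cl)=O
Why: Acylation of the one remaining free hydroxyl (C2) with retention; pyridine instead of a trialkylamine avoids deconjugation of the tigloyl unit through a vinylketene.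

Step 15
Reactants: 20 (2S,6R,7S,8R)-15-acetoxy-2-tigloyloxy-8-(triethylsilyloxy)germacra-1(10)Z,4,11(13)-trien-12,6-olide
Product: 21 (2S,6R,7R,8R)-15-acetoxy-8-hydroxy-2-tigloyloxygermacra-1(10)Z,4,11(13)-trien-12,6-olide (CNP0129394.2)
Conditions: HF·pyridine, pyridine, THF, 0 °C
Reagents that add atoms: none
Why: Fluoride cleavage of the triethylsilyl ether under buffered, weakly acidic conditions that spare the allylic esters and the alpha-methylene lactone.

**Compound list**
1 | 2-allylphenol | C=CCc1ccccc1O | starting material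
2 | 2-allyl-4-methoxyphenol | C=CCc1cc(OC)ccc1O | intermediate
3 | 2-allyl-4,4-dimethoxycyclohexa-2,5-dien-1-one | C=CCC1=CC(OC)(OC)C=CC1=O | intermediate
4 | (5S)-2-allyl-4,4-dimethoxy-5-[(trimethylsilyl)ethynyl]cyclohex-2-en-1-one | C=CCC1=CC(OC)(OC)[C@H](C#C[Si](C)(C)C)CC1=O | intermediate
5 | propargyl alcohol | C#CCO | starting material
6 | (2Z)-3-iodo-2-methylprop-2-en-1-ol | OC/C(C)=C\I | intermediate
7 | (1Z)-3-bromo-1-iodo-2-methylprop-1-ene | BrC/C(C)=C\I | intermediate
8 | (5S,6R)-2-allyl-6-[(2Z)-3-iodo-2-methylprop-2-en-1-yl]-4,4-dimethoxy-5-[(trimethylsilyl)ethynyl]cyclohex-2-en-1-one | C=CCC1=CC(OC)(OC)[C@H](C#C[Si](C)(C)C)[C@@H](C/C(C)=C\I)C1=O | intermediate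
9 | (5S,6R)-2-allyl-6-[(2Z)-3-iodo-2-methylprop-2-en-1-yl]-5-[(trimethylsilyl)ethynyl]cyclohex-2-ene-1,4-dione | C=CCC1=CC(=O)[C@H](C#C[Si](C)(C)C)[C@@H](C/C(C)=C\I)C1=O | intermediate
10 | (4R,5S,6R)-2-allyl-4-hydroxy-6-[(2Z)-3-iodo-2-methylprop-2-en-1-yl]-5-[(trimethylsilyl)ethynyl]cyclohex-2-en-1-one | C=CCC1=C[C@@H](O)[C@H](C#C[Si](C)(C)C)[C@@H](C/C(C)=C\I)C1=O | intermediate
11 | (5R,6S,7R)-3-allyl-5-hydroxy-7-[(2Z)-3-iodo-2-methylprop-2-en-1-yl]-6-[(trimethylsilyl)ethynyl]-6,7-dihydrooxepin-2(5H)-one | C=CCC1=C[C@@H](O)[C@H](C#C[Si](C)(C)C)[C@@H](C/C(C)=C\I)OC1=O | intermediate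
12 | (5R)-3-allyl-5-[(1R,2R,4Z)-2-hydroxy-5-iodo-4-methyl-1-[(trimethylsilyl)ethynyl]pent-4-en-1-yl]furan-2(5H)-one | C=CCC1=C[C@H]([C@H](C#C[Si](C)(C)C)[C@H](O)C/C(C)=C\I)OC1=O | intermediate
13 | (5R)-3-allyl-5-[(1S,2R,4Z)-5-iodo-4-methyl-2-(triethylsilyloxy)-1-[(trimethylsilyl)ethynyl]pent-4-en-1-yl]furan-2(5H)-one | C=CCC1=C[C@H]([C@H](C#C[Si](C)(C)C)[C@H](O[Si](CC)(CC)CC)C/C(C)=C\I)OC1=O | intermediate
14 | 2-{(5R)-5-[(1S,2R,4Z)-5-iodo-4-methyl-2-(triethylsilyloxy)-1-[(trimethylsilyl)ethynyl]pent-4-en-1-yl]-2-oxo-2,5-dihydrofuran-3-yl}acetaldehyde | O=CCC1=C[C@H]([C@H](C#C[Si](C)(C)C)[C@H](O[Si](CC)(CC)CC)C/C(C)=C\I)OC1=O | intermediate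
15 | (2S,6R,7S,8R)-macrocyclic butenolide alcohol (ten-membered ring, 1(10)Z, C15(=O)–O bridge C4→C6, 2-OH, 7-(trimethylsilyl)ethynyl, 8-triethylsilyloxy) | O=C1O[C@@H]2C=C1C[C@H](O)/C=C(/C)C[C@@H](O[Si](CC)(CC)CC)[C@H]2C#C[Si](C)(C)C | intermediate
16 | (2S,6R,7S,8R)-4-(hydroxymethyl)-10-methyl-8-(triethylsilyloxy)-7-[(trimethylsilyl)ethynyl]cyclodeca-1(10)Z,4-diene-2,6-diol | O[C@@H]1/C=C(\CO)C[C@H](O)/C=C(/C)C[C@@H](O[Si](CC)(CC)CC)[C@H]1C#C[Si](C)(C)C | intermediate
17 | (2S,6R,7S,8R)-7-ethynyl-4-(hydroxymethyl)-10-methyl-8-(triethylsilyloxy)cyclodeca-1(10)Z,4-diene-2,6-diol | O[C@@H]1/C=C(\CO)C[C@H](O)/C=C(/C)C[C@@H](O[Si](CC)(CC)CC)[C@H]1C#C | intermediate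
18 | (2S,6R,7S,8R)-2,15-dihydroxy-8-(triethylsilyloxy)germacra-1(10)Z,4,11(13)-trien-12,6-olide | C=C1C(=O)O[C@@H]2/C=C(\CO)C[C@H](O)/C=C(/C)C[C@@H](O[Si](CC)(CC)CC)[C@@H]12 | intermediate
19 | (2S,6R,7S,8R)-15-acetoxy-2-hydroxy-8-(triethylsilyloxy)germacra-1(10)Z,4,11(13)-trien-12,6-olide | C=C1C(=O)O[C@@H]2/C=C(\COC(C)=O)C[C@H](O)/C=C(/C)C[C@@H](O[Si](CC)(CC)CC)[C@@H]12 | intermediate
20 | (2S,6R,7S,8R)-15-acetoxy-2-tigloyloxy-8-(triethylsilyloxy)germacra-1(10)Z,4,11(13)-trien-12,6-olide | C=C1C(=O)O[C@@H]2/C=C(\COC(C)=O)C[C@H](OC(=O)/C(C)=C/C)/C=C(/C)C[C@@H](O[Si](CC)(CC)CC)[C@@H]12 | intermediate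
21 | (2S,6R,7R,8R)-15-acetoxy-8-hydroxy-2-tigloyloxygermacra-1(10)Z,4,11(13)-trien-12,6-olide (CNP0129394.2) | C=C1C(=O)O[C@@H]2/C=C(\COC(C)=O)C[C@H](OC(=O)/C(C)=C/C)/C=C(/C)C[C@@H](O)[C@@H]12 | target

**Step count and risks**
Total step count: 15. Longest linear sequence: 13 steps (steps 1, 2 and 5–15 from 2-allylphenol); steps 3 and 4 form a two-step side branch.

Three steps most likely to fail:

1. Step 2 (enantio- and regioselective conjugate alkynylation of the cross-conjugated ketal dienone). The method is established for simple cyclohexenones; here the neighbouring ketal and the second enone may lower rate or selectivity. Fallback, setting out from 3 and returning at 9: the dimethyl ketal is exchanged with threo-hydrobenzoin as a single enantiomer (pyridinium tosylate, benzene, removal of methanol) to give the C2-symmetric spiroketal F1. Its phenyl groups shield one face of the C7=C8 enone, so the same aluminium acetylide with an achiral nickel catalyst (Ni(acac)2, iBu2AlH cat.) adds under auxiliary control to give the adduct F2. Alkylation of F2 with 7 as in step 5 gives the trans-alkylated spiroketal F3, and aqueous acid releases the diol and delivers 9. Whichever enantiomer of the diol gives (10S)-F2 is used.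

2. Step 7 (Baeyer–Villiger oxidation of a conjugated, alpha'-branched enone in the presence of two alkenes and a vinyl iodide). Risks are slow reaction of the conjugated carbonyl, competing alkenyl migration and oxidation elsewhere. Fallback, setting out from 10 and returning at 12: Me3SiOTf/Et3N converts 10 into the bis(trimethylsilyl) dienol ether F4 (enol ether across C15=C8, silyl ether on O6). One equivalent of ozone at −78 °C followed by Me2S cleaves only this electron-rich C15=C8 bond, and acidic work-up lactonises the C15 acid onto O6 to give the keto-butenolide F5 (C8 ketone). Reagent-controlled reduction with (S)-2-methyl-CBS-oxazaborolidine and catecholborane (branched C7 side as the large group) then sets the (8R)-carbinol and gives 12.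

3. Step 10 (ten-membered ring closure and configuration at C2). The ring closes across a rigid butenolide, and the facial selectivity at the aldehyde cannot be predicted with confidence. Fallback, setting out from 14 and returning at 16: if the closure delivers mainly the (2R)-alcohol F6, it is not acylated directly. A Mitsunobu reaction with benzoic acid (PPh3, diisopropyl azodicarboxylate) inverts C2 to give the (2S)-benzoate F7. The iBu2AlH treatment of step 11 then removes the benzoate as benzyl alcohol in the same operation that reduces the butenolide, giving 16 and, after the carbonate stage, 17.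

**Further compounds**
F1 | step 2 | 7-allyl-trans-2,3-diphenyl-1,4-dioxaspiro[4.5]deca-6,9-dien-8-one (the SMILES of F1–F3 omit the configuration of the hydrobenzoin unit) | C=CCC1=CC2(OC(c3ccccc3)C(c3ccccc3)O2)C=CC1=O
F2 | step 2 | (10S)-7-allyl-trans-2,3-diphenyl-10-[(trimethylsilyl)ethynyl]-1,4-dioxaspiro[4.5]dec-6-en-8-one | C=CCC1=CC2(OC(c3ccccc3)C(c3ccccc3)O2)[C@H](C#C[Si](C)(C)C)CC1=O
F3 | step 2 | (9R,10S)-7-allyl-9-[(2Z)-3-iodo-2-methylprop-2-en-1-yl]-trans-2,3-diphenyl-10-[(trimethylsilyl)ethynyl]-1,4-dioxaspiro[4.5]dec-6-en-8-one | C=CCC1=CC2(OC(c3ccccc3)C(c3ccccc3)O2)[C@H](C#C[Si](C)(C)C)[C@@H](C/C(C)=C\I)C1=O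
F4 | step 7 | (5S,6R)-2-allyl-4-[(2Z)-3-iodo-2-methylprop-2-en-1-yl]-3,6-bis(trimethylsilyloxy)-5-[(trimethylsilyl)ethynyl]cyclohexa-1,3-diene | C=CCC1=C[C@@H](O[Si](C)(C)C)[C@H](C#C[Si](C)(C)C)C(C/C(C)=C\I)=C1O[Si](C)(C)C
F5 | step 7 | (5R)-3-allyl-5-[(1S,4Z)-5-iodo-4-methyl-2-oxo-1-[(trimethylsilyl)ethynyl]pent-4-en-1-yl]furan-2(5H)-one | C=CCC1=C[C@H]([C@H](C#C[Si](C)(C)C)C(=O)C/C(C)=C\I)OC1=O
F6 | step 10 | (2R,6R,7S,8R)-macrocyclic butenolide alcohol (C2 epimer of 15) | O=C1O[C@@H]2C=C1C[C@@H](O)/C=C(/C)C[C@@H](O[Si](CC)(CC)CC)[C@H]2C#C[Si](C)(C)C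
F7 | step 10 | (2S,6R,7S,8R)-macrocyclic butenolide 2-benzoate | O=C1O[C@@H]2C=C1C[C@H](OC(=O)c3ccccc3)/C=C(/C)C[C@@H](O[Si](CC)(CC)CC)[C@H]2C#C[Si](C)(C)C
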